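**Strategy.** Ferulate numbering is used (C1 chain, C3 OMe, C4 OH, C5 biaryl carbon). The phenolic oxygens O4 and O4′ are 1,6-related through C4–C5–C5′–C4′. A single bridging atom therefore makes C5–C5′ the closing bond of a seven-membered ring. Instead of dimerising free phenols, four methyl dihydroferulate units are hung on one boron atom. Anodic oxidation of this tetra(aryloxy)borate anion couples its ligands pairwise, closing two dibenzo-1,3,2-dioxaborepine rings and forming two biaryl bonds in one operation. C1 and C3 are blocked, the B–O bonds exclude C–O coupling, and the ring size excludes ortho–meta′ coupling. The precursor is one achiral salt made from a commercial C10 acid.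

Key step: step 3

Remark on the chemistry: the target has no stereocentre, and its biaryl axis (only OH and H ortho to it on each ring) rotates freely at room temperature. The SMILES therefore describes one achiral compound and no enantioselective step is needed.

Step 1
Reactants: 1 3-(4-hydroxy-3-methoxyphenyl)propanoic acid (dihydroferulic acid)
Product: 2 methyl 3-(4-hydroxy-3-methoxyphenyl)propanoate
Conditions: MeOH, cat. H2SO4, reflux
Reagents that add atoms: methanol, CO
Why: Fischer esterification in excess methanol is selective for the carboxylic acid (phenol and aryl methyl ether are inert) and masks the group that would otherwise bind boron in step 2 and trap the oxidised ring as a C1 spirolactone in step 3; no stereocentre is involved.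

Step 2
Reactants: 2 methyl 3-(4-hydroxy-3-methoxyphenyl)propanoate (4 equiv per boron)
Product: 3 sodium tetrakis[2-methoxy-4-(3-methoxy-3-oxopropyl)phenoxy]borate
Conditions: B(OMe)3 (0.25 equiv), NaOMe (0.25 equiv), toluene, 110 °C, MeOH distilled off, N2
Reagents that add atoms: trimethyl borate, COB(OC)OC; sodium methoxide, [Na+].[O-]C
Why: Ligand exchange (transesterification) at boron: the phenol, far more acidic than methanol, displaces methoxide from the tetramethoxyborate formed in the flask, distillation of methanol drives the equilibrium to the homoleptic tetra(aryloxy)borate, and the methyl esters can only undergo degenerate exchange with methoxide.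

Step 3
Reactants: 3 sodium tetrakis[2-methoxy-4-(3-methoxy-3-oxopropyl)phenoxy]borate
Product: 5 dimethyl 3,3'-(6,6'-dihydroxy-5,5'-dimethoxybiphenyl-3,3'-diyl)dipropanoate, via spirocyclic sodium bis(biphenyldiolato)borate 4 (not isolated)
Conditions: undivided cell, Pt anode, Pt cathode, MeCN (no added electrolyte), constant current 5 mA cm−2, 4 F per mol of 3, rt, N2; then 1 M HCl, EtOAc
Reagents that add atoms: none
Why: Template-directed anodic phenol coupling of a tetra(aryloxy)borate (anodic dehydrogenative aryl–aryl coupling): a B-bound aryloxy ligand gives up one electron at low potential, its C5 (the only ortho or para carbon still bearing H, since C1 carries the chain and C3 the OMe) bonds to C5′ of a geminal ligand held within reach by the tetrahedral O–B–O angle, and a second electron and two protons are lost on rearomatisation, the protons being reduced to H2 at the cathode. Each of the two rings that close is a seven-membered dibenzo-1,3,2-dioxaborepine, closed ligand-to-ligand by ortho–ortho′ C–C bond formation (formally a 7-endo attack on the C4′=C5′ π bond), and the resulting bis(biphenyl-2,2′-diolato)borate belongs to a well-known, unstrained chelate type. No stereocentre is formed, and the new axis, flanked only by O and H, is configurationally labile. The step needs C–C over C–O coupling, ortho–ortho′ over ortho–meta′ coupling and dimer over oligomer: both oxygens are tied up as B–O bonds, C6′ or C2′ of a neighbouring ligand could reach C5 only through a strained meta-bridged medium ring, Coulomb repulsion between the anions disfavours intermolecular coupling, and each ligand finds one partner before the chelate, which should be harder to oxidise than the open borate, is formed. Methyl esters, aryl methyl ethers and MeCN are inert at the potential needed, the salt is its own supporting electrolyte, and the mild acid work-up hydrolyses the B–O bonds of 4 and releases two molecules of 5 per boron.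

Step 4
Reactants: 5 dimethyl 3,3'-(6,6'-dihydroxy-5,5'-dimethoxybiphenyl-3,3'-diyl)dipropanoate
Product: 6 3,3'-(6,6'-dihydroxy-5,5'-dimethoxybiphenyl-3,3'-diyl)dipropanoic acid (target, CNP0122720.0)
Conditions: LiOH (excess), degassed THF/H2O, rt, N2; then 1 M HCl
Reagents that add atoms: lithium hydroxide, [Li+].[OH-]
Why: Saponification (BAc2 ester hydrolysis) of two unhindered methyl esters followed by acidification; exclusion of oxygen protects the electron-rich biphenolate, the aryl methyl ethers and the biaryl bond are inert to hydroxide, and no stereocentre is at stake.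

**Compound list**

1 | 3-(4-hydroxy-3-methoxyphenyl)propanoic acid | COc1cc(CCC(=O)O)ccc1O | starting material
2 | methyl 3-(4-hydroxy-3-methoxyphenyl)propanoate | COC(=O)CCc1ccc(O)c(OC)c1 | intermediate
3 | sodium tetrakis[2-methoxy-4-(3-methoxy-3-oxopropyl)phenoxy]borate | [Na+].COC(=O)CCc1ccc(O[B-](Oc2ccc(CCC(=O)OC)cc2OC)(Oc2ccc(CCC(=O)OC)cc2OC)Oc2ccc(CCC(=O)OC)cc2OC)c(OC)c1 | intermediate
4 | sodium bis[3,3'-dimethoxy-5,5'-bis(3-methoxy-3-oxopropyl)biphenyl-2,2'-diolato]borate | [Na+].COC(=O)CCc1cc(OC)c2O[B-]3(Oc4c(OC)cc(CCC(=O)OC)cc4-c4cc(CCC(=O)OC)cc(OC)c4O3)Oc3c(OC)cc(CCC(=O)OC)cc3-c2c1 | intermediate (not isolated)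
5 | dimethyl 3,3'-(6,6'-dihydroxy-5,5'-dimethoxybiphenyl-3,3'-diyl)dipropanoate | COC(=O)CCc1cc(OC)c(O)c(-c2cc(CCC(=O)OC)cc(OC)c2O)c1 | intermediate
6 | 3,3'-(6,6'-dihydroxy-5,5'-dimethoxybiphenyl-3,3'-diyl)dipropanoic acid | COc1cc(CCC(=O)O)cc(-c2cc(CCC(=O)O)cc(OC)c2O)c1O | target

Total step count: 4. Longest linear sequence: 4.

**Steps most likely to fail**

Step 3 (key step). After the first electron transfer the oxidised ligand may dissociate from boron, so that template control is lost. Other processes to fear are two-electron oxidation with loss of a benzylic C7 proton (quinone methide formation), passivation of the anode by polymer films, and further oxidation of the coupled product. The fallback replaces oxidative by reductive aryl–aryl bond formation. It sets out from 2 and comes back at 5. Bromination ortho to the free phenol (Br2, AcOH) should give methyl 3-(3-bromo-4-hydroxy-5-methoxyphenyl)propanoate F1. O-Benzylation (BnBr, K2CO3, DMF) gives methyl 3-[4-(benzyloxy)-3-bromo-5-methoxyphenyl]propanoate F2. Nickel(0)-catalysed reductive homocoupling (NiCl2(PPh3)2, Zn, Et4NI, THF, 50 °C) gives dimethyl 3,3'-[6,6'-bis(benzyloxy)-5,5'-dimethoxybiphenyl-3,3'-diyl]dipropanoate F3. Hydrogenolysis (H2, Pd/C, EtOAc) then returns 5.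

Step 2. Incomplete ligand exchange, or hydrolysis by traces of water, would leave a mixture of methoxy, hydroxy and aryloxy borates with free phenol, and the electrolysis substrate would then be ill defined. The fallback gives up the template. It sets out from 2 and comes back at 5 in one operation, by intermolecular phenoxyl radical dimerisation with laccase and O2 (acetate buffer pH 5/acetone, rt). Selectivity then rests only on the blocked C1 and C3 positions. No new compound is made (F0).

Step 4. The electron-rich biphenolate generated by hydroxide may be oxidised by adventitious air to quinoid and oligomeric material before both esters are cleaved. The fallback uses an ester that is removed under neutral reductive conditions, so that no phenolate is generated at the end. It sets out from 1 and comes back at 6.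
- Selective alkylation of the carboxylate (BnBr, KHCO3, DMF) gives benzyl 3-(4-hydroxy-3-methoxyphenyl)propanoate F4.
- Protonolysis of NaBH4 (0.25 equiv, THF, reflux; no alkoxide is present, so no transesterification) gives sodium tetrakis{4-[3-(benzyloxy)-3-oxopropyl]-2-methoxyphenoxy}borate F5.
- Electrolysis as in step 3 gives sodium bis{5,5'-bis[3-(benzyloxy)-3-oxopropyl]-3,3'-dimethoxybiphenyl-2,2'-diolato}borate F6.
- Acid work-up hydrolyses this to dibenzyl 3,3'-(6,6'-dihydroxy-5,5'-dimethoxybiphenyl-3,3'-diyl)dipropanoate F7.
- Hydrogenolysis (H2, Pd/C, EtOAc) gives 6.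

**Further compounds**

F1 | step 3 | methyl 3-(3-bromo-4-hydroxy-5-methoxyphenyl)propanoate | COC(=O)CCc1cc(Br)c(O)c(OC)c1
F2 | step 3 | methyl 3-[4-(benzyloxy)-3-bromo-5-methoxyphenyl]propanoate | COC(=O)CCc1cc(Br)c(OCc2ccccc2)c(OC)c1
F3 | step 3 | dimethyl 3,3'-[6,6'-bis(benzyloxy)-5,5'-dimethoxybiphenyl-3,3'-diyl]dipropanoate | COC(=O)CCc1cc(OC)c(OCc2ccccc2)c(-c2cc(CCC(=O)OC)cc(OC)c2OCc2ccccc2)c1
F0 | step 2 | none | none
F4 | step 4 | benzyl 3-(4-hydroxy-3-methoxyphenyl)propanoate | COc1cc(CCC(=O)OCc2ccccc2)ccc1O
F5 | step 4 | sodium tetrakis{4-[3-(benzyloxy)-3-oxopropyl]-2-methoxyphenoxy}borate | [Na+].COc1cc(CCC(=O)OCc2ccccc2)ccc1O[B-](Oc1ccc(CCC(=O)OCc2ccccc2)cc1OC)(Oc1ccc(CCC(=O)OCc2ccccc2)cc1OC)Oc1ccc(CCC(=O)OCc2ccccc2)cc1OC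
F6 | step 4 | sodium bis{5,5'-bis[3-(benzyloxy)-3-oxopropyl]-3,3'-dimethoxybiphenyl-2,2'-diolato}borate | [Na+].O=C(CCc1cc(OC)c2O[B-]3(Oc4c(OC)cc(CCC(=O)OCc5ccccc5)cc4-c4cc(CCC(=O)OCc5ccccc5)cc(OC)c4O3)Oc3c(OC)cc(CCC(=O)OCc4ccccc4)cc3-c2c1)OCc1ccccc1
F7 | step 4 | dibenzyl 3,3'-(6,6'-dihydroxy-5,5'-dimethoxybiphenyl-3,3'-diyl)dipropanoate | COc1cc(CCC(=O)OCc2ccccc2)cc(-c2cc(CCC(=O)OCc3ccccc3)cc(OC)c2O)c1O
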